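## The problem

The target 25 is a cis-fused 1-benzoxepine. Ring A (C6, C7, C8, C9, C10, C11) is a cyclohexane with a gem-dimethyl carbon (C11), a secondary neopentyl bromide (C10) and a fully substituted ether carbon (C7, bearing CH3). Ring B (O, C2, C3, C4, C5, C6, C7) is an oxepene with a C3=C4 double bond, a hydroxymethyl group (C12) on C3 and a bromomethyl group (C1) on C2. Four stereocentres must be set: C7 (S), C6 (R; C5 and the ring oxygen cis on ring A), C10 (S; bromine on the face opposite to C5 and O) and C2 (R). C7 can control C6 if both sit in a small ring, but C10 is too far from C7 to be induced and C2 is five bonds from ring A, so each of these needs its own source of chirality. The fragile parts are the neopentyl secondary bromide (elimination or 1,2-shift on ionisation), the primary bromide β to the ether oxygen, and the allylic ether/allylic alcohol array. The hardest bond is the tertiary alkyl–O–secondary alkyl ether inside a seven-membered ring. The feature that allows a direct answer is that C2 is a secondary ether carbon flanked by sp2 carbon C3 and by C1. This is the pattern left when the C7 hydroxyl opens a terminal C1–C2 epoxide at its allylic carbon with inversion, and the oxygen released on C1 is the handle for the bromide.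

## Retrosynthesis

**C3=C4 and C12–OH (25 ⇒ 23 ⇒ 22).** No skeletal bond is cut. The allylic alcohol of 25 is traced to spiro epoxide 23 and from there to the C3 exocyclic methylene of 22. The alkene is stored exocyclic because the ring closure below requires it. The forward step must remove a proton from C4 and not from C2.

**C1–Br (22 ⇒ 21).** The primary bromide comes from the primary alcohol of 21 by an Appel reaction. Nothing else in 21 competes, because the C7 oxygen is already an ether.

**O–C2 (21 ⇒ 20).** The ring B ether bond is cut to hydroxy vinyl epoxide 20. This removes ring B and reduces C2 to a stereocentre of a three-carbon chiral-pool unit. The neighbouring cuts are worse: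
- O–C7 would need a tertiary cation and would lose C7.
- A C3=C4 alkene in the precursor would let the C7 oxygen attack C4 in an SN2′ sense and close a tetrahydrofuran.
- With the alkene on C3=C12 that five-membered path does not exist.

The forward reaction must attack C2 rather than C1 (eight-membered) or C12. Attack at C12 would also give a seven-membered ring, so this selectivity has to come from charge at C2 and not from ring size.

**Epoxide and protecting groups (20 ⇒ 18 ⇒ 17).** The epoxide is made from the 1,2-diol of triol 18 by primary tosylation and closure, which leaves C2 untouched. Triol 18 comes from 17, in which the diol is an acetonide and the C7 hydroxyl a triethylsilyl ether. One acid treatment removes both.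

**C3–C4 (17 ⇒ 15 + 4).** A Negishi coupling joins primary iodide 15 (through its zinc reagent 16) to bromoalkene 4. Adding an alkenyl metal to a C4 aldehyde would be shorter but leaves an oxygen on C4. The sp3–sp2 coupling gives C4 as CH2 and the methylene on C3 directly.

**Ring A side chain (15 ⇒ 14 ⇒ 12 ⇒ 11).** Iodide 15 comes from alcohol 14, and 14 from diol 12, the reduction product of bromo lactone 11. The C7 hydroxyl has to be masked before C4 is activated. A free C7–OH next to a C4 leaving group closes a tetrahydrofuran (5-exo-tet), and it would also quench the organozinc. Hence the detour through bis-silyl ether 13.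

**C10–Br (11 ⇒ 10).** The bromide is made from the epimeric alcohol 10 by substitution with inversion. This is done early, on a robust lactone.

**Ring A (10 ⇒ 9).** The C6–C11 bond is cut to epoxy butenolide 9. Cp2TiCl-mediated radical cyclisation forms ring A, fixes C6 cis to the C7 oxygen through the lactone ring, and carries C10 from the epoxide.

**Butenolide and epoxide (9 ⇒ 8 ⇒ 7 ⇒ 5 + 6).** Ring-closing metathesis of epoxy acrylate 8 gives 9. Compound 8 comes from Shi epoxidation of linalyl acrylate 7, made from (S)-linalool 5 and acryloyl chloride 6. Epoxidation precedes metathesis so that the trisubstituted alkene cannot take part in ring closure.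

**Bromoalkene (4 ⇒ 3 ⇒ 2 ⇒ 1).** Compound 4 comes from (R)-glyceraldehyde acetonide 1 by methylenation to 2, bromine addition to 3 and regioselective loss of HBr.

## Roads not taken

**Alternative 1:** The cut is C6–C11 of ring A. In the forward step Cp2TiCl (trivalent titanium, from Cp2TiCl2 and zinc) opens epoxy butenolide A1 to the C11 radical, which adds 6-exo to C6 and gives cis-fused hydroxy lactone A2.
- Merits: one step makes ring A, fixes the C6/C7 relationship through the lactone and carries the C10 oxygen. It is short from linalool, and its stereochemistry rests on a cheap terpene and a reagent-controlled epoxidation.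
- Weak points: it ends at ring A. C10 carries oxygen of the configuration that then needs an invertive neopentyl substitution. It offers nothing for the tertiary ether, the seven-membered ring or C2.
- Comparison: for ring A this road is as good as any, and the chosen plan uses the same reaction as step 7 (A1 and A2 are identical with 9 and 10). The chosen plan adds the answer for ring B and C2, which is the harder half of the target.

**Alternative 2:** The cuts are C5–C6 and C7–O. In the forward step Mn(OAc)3 (trivalent manganese) in its parent acid generates a carboxymethyl radical that adds to C6 of bromocyclohexene A3. Oxidation at C7 and carboxylate capture give cis-fused bromo lactone A4, identical with 11.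
- Merits: one step to the bromo lactone, with the bromine present from the start. This avoids the neopentyl substitution of the chosen plan (step 8), and in that respect the road is better.
- Weak points: enantiopure A3 is not at hand and contains the same neopentyl bromide. The radical must attack C6 next to quaternary C11. Only the distant C10 bromine distinguishes the alkene faces. C7 passes through a cation under hot acidic, oxidising conditions, beside a secondary bromide prone to elimination.
- Comparison: the chosen plan sets against this a named control element for every centre (C7 from linalool, C10 from the Shi catalyst, C6 from the lactone ring), and accepts one difficult substitution.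

**Alternative 3:** The cuts are C2–C3 and C4–C5. In the forward step dihydrofuran A5 and methyl propiolate A6 combine under EtAlCl2 in a stepwise [2+2], and the cyclobutene opens to dihydrooxepine ester A7.
- Merits: ring B arises by ring expansion, so no seven-membered closure at a tertiary oxygen is needed. C12 arrives as an ester on C3, and the C3=C4 alkene could follow from conjugate addition at C2 and γ-protonation. This avoids the alkene transposition of the chosen plan and is better there.
- Weak points: A7 lacks C1 and the C2 stereocentre. A one-carbon nucleophile would have to add to C2 with only ring A to direct it. The enol ether carbon C5 is flanked by the hindered C6. The Lewis acid meets an acid-labile enol ether and a secondary bromide. A5 itself comes from the same bromo lactone 11, so no ring A work is saved.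
- Comparison: the step count is similar, but the chosen plan sets C2 by a stereospecific inversion of a chiral-pool epoxide rather than by substrate-controlled addition.

Key step: step 15

Remark: (S)-linalool and (R)-glyceraldehyde acetonide are taken as commercial materials of high enantiomeric purity; two centres made and destroyed within the route (the CHBr carbon of 3 and spiro carbon C3 of 23) are carried as epimer mixtures and left undefined in the SMILES.

## Route

Step 1
Reactants: 1 (R)-2,2-dimethyl-1,3-dioxolane-4-carbaldehyde
Product: 2 (S)-4-ethenyl-2,2-dimethyl-1,3-dioxolane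
Conditions: Ph3PCH3Br, KHMDS, THF, −78 to 0 °C
Reagents that add atoms: methyltriphenylphosphonium bromide, C[P+](c1ccccc1)(c1ccccc1)c1ccccc1.[Br-]
Why: Wittig methylenation of an α-alkoxy aldehyde with a non-stabilised ylide at low temperature; the dioxolane stereocentre (future C2) is not touched and only its descriptor changes.

Step 2
Reactants: 2 (S)-4-ethenyl-2,2-dimethyl-1,3-dioxolane
Product: 3 (4R)-4-(1,2-dibromoethyl)-2,2-dimethyl-1,3-dioxolane
Conditions: Br2, CH2Cl2, −78 °C
Reagents that add atoms: bromine, BrBr
Why: Electrophilic anti addition of bromine to the terminal alkene; the new CHBr centre is removed in the next step, so both epimers are used.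

Step 3
Reactants: 3 (4R)-4-(1,2-dibromoethyl)-2,2-dimethyl-1,3-dioxolane
Product: 4 (R)-4-(1-bromoethenyl)-2,2-dimethyl-1,3-dioxolane
Conditions: DBU, DMF, rt
Reagents that add atoms: none
Why: E2 dehydrobromination; the proton on the CHBr carbon is acidified by bromine and the adjacent C–O bond, so HBr is lost toward the terminal carbon and the 2-bromo-1-alkene should form. The dioxolane centre is not involved.

Step 4
Reactants: 5 (S)-linalool; 6 acryloyl chloride
Product: 7 (3S)-3,7-dimethylocta-1,6-dien-3-yl prop-2-enoate
Conditions: Et3N, DMAP (cat.), CH2Cl2, 0 °C to rt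
Reagents that add atoms: none
Why: DMAP-catalysed acylation of the tertiary allylic alcohol; the C7 centre is only esterified.

Step 5
Reactants: 7 (3S)-3,7-dimethylocta-1,6-dien-3-yl prop-2-enoate
Product: 8 (3S)-5-[(2R)-3,3-dimethyloxiran-2-yl]-3-methylpent-1-en-3-yl prop-2-enoate
Conditions: D-fructose-derived Shi ketone (0.3 equiv), Oxone (2KHSO5·KHSO4·K2SO4), K2CO3, Bu4NHSO4, borate buffer pH 10.5, MeCN–CH2(OMe)2–H2O, 0 °C
Reagents that add atoms: Oxone (potassium peroxymonosulfate), [K+].[O-]S(=O)(=O)OO
Why: Shi epoxidation; the chiral dioxirane attacks only the electron-rich trisubstituted alkene, and its spiro transition state should give the (R)-epoxide (future C10) under reagent control. Doing this before metathesis removes the alkene that could otherwise close a cyclopentene.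

Step 6
Reactants: 8 (3S)-5-[(2R)-3,3-dimethyloxiran-2-yl]-3-methylpent-1-en-3-yl prop-2-enoate
Product: 9 (5S)-5-{2-[(2R)-3,3-dimethyloxiran-2-yl]ethyl}-5-methylfuran-2(5H)-one
Conditions: second-generation Grubbs catalyst (H2IMes)(PCy3)Cl2Ru=CHPh (5 mol%), toluene (0.01 M), 80 °C
Reagents that add atoms: none
Why: Ring-closing metathesis of the acrylate with the vinyl group gives the butenolide with loss of ethylene; the epoxide is inert to the ruthenium carbene.

Step 7
Reactants: 9 (5S)-5-{2-[(2R)-3,3-dimethyloxiran-2-yl]ethyl}-5-methylfuran-2(5H)-one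
Product: 10 (3aR,5R,7aS)-5-hydroxy-4,4,7a-trimethylhexahydro-1-benzofuran-2(3H)-one
Conditions: Cp2TiCl2 (2.5 equiv), Zn dust, THF, rt; then 1 M HCl
Reagents that add atoms: none
Why: Cp2TiCl (trivalent titanium) opens the epoxide homolytically to the tertiary C11 radical, which adds 6-exo-trig to butenolide carbon C6; a second Cp2TiCl reduces the α-carbonyl radical to a titanium enolate that is protonated on work-up. The tether can reach only the face of the butenolide on which it is attached, so C6 is set cis to the C7 oxygen; C10 is carried from the epoxide, with the titanium alkoxide equatorial in the chair-like transition state.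

Step 8
Reactants: 10 (3aR,5R,7aS)-5-hydroxy-4,4,7a-trimethylhexahydro-1-benzofuran-2(3H)-one
Product: 11 (3aR,5S,7aS)-5-bromo-4,4,7a-trimethylhexahydro-1-benzofuran-2(3H)-one
Conditions: CBr4, PPh3, toluene, 0 to 60 °C
Reagents that add atoms: carbon tetrabromide, BrC(Br)(Br)Br
Why: Appel reaction; bromide displaces the oxyphosphonium group in an SN2 sense, so C10 is inverted to the (S)-bromide; the lactone is inert and its acceptor effect disfavours ionisation.

Step 9
Reactants: 11 (3aR,5S,7aS)-5-bromo-4,4,7a-trimethylhexahydro-1-benzofuran-2(3H)-one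
Product: 12 (1S,2R,4S)-4-bromo-2-(2-hydroxyethyl)-1,3,3-trimethylcyclohexan-1-ol
Conditions: LiBH4, THF, 0 °C to rt
Reagents that add atoms: none
Why: Borohydride reduction of the lactone to the primary/tertiary diol; the hindered secondary bromide is not attacked by this mild hydride.

Step 10
Reactants: 12 (1S,2R,4S)-4-bromo-2-(2-hydroxyethyl)-1,3,3-trimethylcyclohexan-1-ol
Product: 14 2-[(1R,2S,5S)-5-bromo-2,6,6-trimethyl-2-(triethylsilyloxy)cyclohexyl]ethan-1-ol, via bis(triethylsilyl) ether 13 (not isolated)
Conditions: TESOTf (2.5 equiv), 2,6-lutidine, CH2Cl2, −78 to 0 °C; then MeOH, PPTS, 0 °C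
Reagents that add atoms: triethylsilyl trifluoromethanesulfonate, CC[Si](CC)(CC)OS(=O)(=O)C(F)(F)F
Why: Exhaustive silylation followed by selective acid methanolysis of the primary silyl ether, which is far faster than that of the hindered tertiary one. The C7 oxygen must be masked because a free hydroxyl would close a tetrahydrofuran onto an activated C4 and would quench the organozinc of step 12.

Step 11
Reactants: 14 2-[(1R,2S,5S)-5-bromo-2,6,6-trimethyl-2-(triethylsilyloxy)cyclohexyl]ethan-1-ol
Product: 15 {[(1S,2R,4S)-4-bromo-2-(2-iodoethyl)-1,3,3-trimethylcyclohexyl]oxy}triethylsilane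
Conditions: I2, PPh3, imidazole, CH2Cl2, 0 °C to rt
Reagents that add atoms: iodine, II
Why: Appel-type iodination of the primary alcohol; imidazole buffers the medium so the tertiary silyl ether survives.

Step 12
Reactants: 15 {[(1S,2R,4S)-4-bromo-2-(2-iodoethyl)-1,3,3-trimethylcyclohexyl]oxy}triethylsilane; 4 (R)-4-(1-bromoethenyl)-2,2-dimethyl-1,3-dioxolane
Product: 17 (4S)-4-{4-[(1R,2S,5S)-5-bromo-2,6,6-trimethyl-2-(triethylsilyloxy)cyclohexyl]but-1-en-2-yl}-2,2-dimethyl-1,3-dioxolane, via alkylzinc iodide 16 (not isolated)
Conditions: Zn dust (TMSCl/BrCH2CH2Br-activated), DMA, rt; then 4, Pd(OAc)2 (3 mol%), SPhos (6 mol%), THF, rt to 40 °C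
Reagents that add atoms: none
Why: Zinc inserts into the primary C–I bond while the neopentyl secondary bromide stays intact; Negishi coupling (oxidative addition of zerovalent palladium into the alkenyl bromide, transmetalation, reductive elimination) forms C3–C4. The dioxolane centre is untouched and only its descriptor changes.

Step 13
Reactants: 17 (4S)-4-{4-[(1R,2S,5S)-5-bromo-2,6,6-trimethyl-2-(triethylsilyloxy)cyclohexyl]but-1-en-2-yl}-2,2-dimethyl-1,3-dioxolane
Product: 18 (2S)-5-[(1R,2S,5S)-5-bromo-2-hydroxy-2,6,6-trimethylcyclohexyl]-3-methylidenepentane-1,2-diol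
Conditions: AcOH–THF–H2O (3:1:1), 45 °C
Reagents that add atoms: none
Why: Mild aqueous acid hydrolyses the terminal acetonide and the triethylsilyl ether in one operation; it is too weak to protonate the 1,1-disubstituted alkene or ionise the allylic alcohol.

Step 14
Reactants: 18 (2S)-5-[(1R,2S,5S)-5-bromo-2-hydroxy-2,6,6-trimethylcyclohexyl]-3-methylidenepentane-1,2-diol
Product: 20 (1S,2R,4S)-4-bromo-1,3,3-trimethyl-2-{3-[(2S)-oxiran-2-yl]but-3-en-1-yl}cyclohexan-1-ol, via primary tosylate 19 (not isolated)
Conditions: TsCl, Et3N, Bu2SnO (cat.), CH2Cl2, 0 °C; then K2CO3, MeOH, rt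
Reagents that add atoms: none
Why: Tin-catalysed tosylation selects the primary hydroxyl of the 1,2-diol through its stannylene acetal; base then closes the epoxide by attack of the C2 alkoxide on C1. No bond to C2 is broken, so the (S) configuration from the chiral pool is retained.

Step 15
Reactants: 20 (1S,2R,4S)-4-bromo-1,3,3-trimethyl-2-{3-[(2S)-oxiran-2-yl]but-3-en-1-yl}cyclohexan-1-ol
Product: 21 [(2R,5aR,7S,9aS)-7-bromo-6,6,9a-trimethyl-3-methylidenedecahydro-1-benzoxepin-2-yl]methanol
Conditions: CSA (0.1 equiv), CH2Cl2 (0.01 M), −20 to 0 °C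
Reagents that add atoms: none
Why: The protonated epoxide is opened by backside attack of the C7 tertiary hydroxyl on allylic carbon C2, forming O–C2 and releasing C1 as CH2OH; the closest known reaction type is the acid-catalysed exo cyclisation of hydroxy epoxides whose attacked carbon is activated by an alkenyl group, used for tetrahydropyrans and oxepanes. Ring B closes in the 7-exo-tet mode. The new centre C2 is set by inversion of the (S)-epoxide carbon and so traces back to (R)-glyceraldehyde, not to ring A. The step must select C2 over C1 and over C12: attack at C1 would be 8-endo at an unactivated primary carbon, and attack at C12 would also give a seven-membered ring but needs full allyl cation character at a primary terminus, whereas under a weak Brønsted acid in a non-polar solvent the charge stays at C2 where the C–O bond is breaking. Keeping the alkene on C3=C12 rather than C3=C4 removes the five-membered SN2′ closure onto C4. The cis arrangement of C5 and O on ring A (C5 equatorial, O axial) holds the hydroxyl gauche to the side chain, and high dilution suppresses intermolecular opening.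

Step 16
Reactants: 21 [(2R,5aR,7S,9aS)-7-bromo-6,6,9a-trimethyl-3-methylidenedecahydro-1-benzoxepin-2-yl]methanol
Product: 22 (2R,5aR,7S,9aS)-7-bromo-2-(bromomethyl)-6,6,9a-trimethyl-3-methylidenedecahydro-1-benzoxepine
Conditions: CBr4, PPh3, CH2Cl2, 0 °C
Reagents that add atoms: carbon tetrabromide, BrC(Br)(Br)Br
Why: Appel bromination of the only hydroxyl, a primary one; C2 is not a reacting centre and the neutral conditions spare the allylic ether and the alkene.

Step 17
Reactants: 22 (2R,5aR,7S,9aS)-7-bromo-2-(bromomethyl)-6,6,9a-trimethyl-3-methylidenedecahydro-1-benzoxepine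
Product: 23 (2R,5aR,7S,9aS)-7-bromo-2-(bromomethyl)-6,6,9a-trimethyloctahydro-2H-spiro[1-benzoxepine-3,2'-oxirane]
Conditions: mCPBA, NaHCO3, CH2Cl2, 0 °C
Reagents that add atoms: 3-chloroperoxybenzoic acid, OOC(=O)c1cccc(Cl)c1
Why: Prilezhaev epoxidation of the only alkene; the configuration at spiro carbon C3 is irrelevant because C3 becomes sp2 again in step 18.

Step 18
Reactants: 23 (2R,5aR,7S,9aS)-7-bromo-2-(bromomethyl)-6,6,9a-trimethyloctahydro-2H-spiro[1-benzoxepine-3,2'-oxirane]
Product: 25 [(2R,5aR,7S,9aS)-7-bromo-2-(bromomethyl)-6,6,9a-trimethyl-2,5,5a,6,7,8,9,9a-octahydro-1-benzoxepin-3-yl]methanol, via allylic trimethylsilyl ether 24 (not isolated)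
Conditions: Me3SiOTf, DBU, toluene, −78 to 0 °C; then citric acid, MeOH
Reagents that add atoms: none
Why: Silyl triflate/amidine isomerisation of a 2,2-disubstituted epoxide to an allylic silyl ether: silylation opens the epoxide at tertiary C3 and DBU removes a β-proton. The C4 methylene is more accessible and more electron-rich than the C2 methine, which is deactivated by oxygen and the bromomethyl group, so the C3=C4 alkene should form; mild acid methanolysis frees the C12 alcohol.

## Compound list

1 | (R)-2,2-dimethyl-1,3-dioxolane-4-carbaldehyde ((R)-glyceraldehyde acetonide) | O=C[C@H]1COC(C)(C)O1 | starting material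
2 | (S)-4-ethenyl-2,2-dimethyl-1,3-dioxolane | C=C[C@H]1COC(C)(C)O1 | intermediate
3 | (4R)-4-(1,2-dibromoethyl)-2,2-dimethyl-1,3-dioxolane (both epimers at CHBr) | BrCC(Br)[C@H]1COC(C)(C)O1 | intermediate
4 | (R)-4-(1-bromoethenyl)-2,2-dimethyl-1,3-dioxolane | C=C(Br)[C@H]1COC(C)(C)O1 | intermediate
5 | (S)-(+)-linalool | C=C[C@@](C)(O)CCC=C(C)C | starting material
6 | acryloyl chloride | C=CC(=O)Cl | starting material
7 | (3S)-3,7-dimethylocta-1,6-dien-3-yl prop-2-enoate | C=C[C@@](C)(OC(=O)C=C)CCC=C(C)C | intermediate
8 | (3S)-5-[(2R)-3,3-dimethyloxiran-2-yl]-3-methylpent-1-en-3-yl prop-2-enoate | C=C[C@@](C)(OC(=O)C=C)CC[C@H]1OC1(C)C | intermediate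
9 | (5S)-5-{2-[(2R)-3,3-dimethyloxiran-2-yl]ethyl}-5-methylfuran-2(5H)-one | C[C@@]1(CC[C@H]2OC2(C)C)OC(=O)C=C1 | intermediate
10 | (3aR,5R,7aS)-5-hydroxy-4,4,7a-trimethylhexahydro-1-benzofuran-2(3H)-one | CC1(C)[C@H]2CC(=O)O[C@@]2(C)CC[C@H]1O | intermediate
11 | (3aR,5S,7aS)-5-bromo-4,4,7a-trimethylhexahydro-1-benzofuran-2(3H)-one | CC1(C)[C@H]2CC(=O)O[C@@]2(C)CC[C@@H]1Br | intermediate
12 | (1S,2R,4S)-4-bromo-2-(2-hydroxyethyl)-1,3,3-trimethylcyclohexan-1-ol | CC1(C)[C@@H](CCO)[C@@](C)(O)CC[C@@H]1Br | intermediate
13 | bis(triethylsilyl) ether of 12 | CC1(C)[C@@H](CCO[Si](CC)(CC)CC)[C@@](C)(O[Si](CC)(CC)CC)CC[C@@H]1Br | intermediate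
14 | 2-[(1R,2S,5S)-5-bromo-2,6,6-trimethyl-2-(triethylsilyloxy)cyclohexyl]ethan-1-ol | CC1(C)[C@@H](CCO)[C@@](C)(O[Si](CC)(CC)CC)CC[C@@H]1Br | intermediate
15 | {[(1S,2R,4S)-4-bromo-2-(2-iodoethyl)-1,3,3-trimethylcyclohexyl]oxy}triethylsilane | CC1(C)[C@@H](CCI)[C@@](C)(O[Si](CC)(CC)CC)CC[C@@H]1Br | intermediate
16 | alkylzinc iodide from 15 (C4–ZnI) | CC1(C)[C@@H](CC[Zn]I)[C@@](C)(O[Si](CC)(CC)CC)CC[C@@H]1Br | intermediate
17 | (4S)-4-{4-[(1R,2S,5S)-5-bromo-2,6,6-trimethyl-2-(triethylsilyloxy)cyclohexyl]but-1-en-2-yl}-2,2-dimethyl-1,3-dioxolane | CC1(C)[C@@H](CCC(=C)[C@H]2COC(C)(C)O2)[C@@](C)(O[Si](CC)(CC)CC)CC[C@@H]1Br | intermediate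
18 | (2S)-5-[(1R,2S,5S)-5-bromo-2-hydroxy-2,6,6-trimethylcyclohexyl]-3-methylidenepentane-1,2-diol | CC1(C)[C@@H](CCC(=C)[C@H](O)CO)[C@@](C)(O)CC[C@@H]1Br | intermediate
19 | primary 4-methylbenzenesulfonate of 18 (at C1) | CC1(C)[C@@H](CCC(=C)[C@H](O)COS(=O)(=O)c2ccc(C)cc2)[C@@](C)(O)CC[C@@H]1Br | intermediate
20 | (1S,2R,4S)-4-bromo-1,3,3-trimethyl-2-{3-[(2S)-oxiran-2-yl]but-3-en-1-yl}cyclohexan-1-ol | CC1(C)[C@@H](CCC(=C)[C@H]2CO2)[C@@](C)(O)CC[C@@H]1Br | intermediate
21 | [(2R,5aR,7S,9aS)-7-bromo-6,6,9a-trimethyl-3-methylidenedecahydro-1-benzoxepin-2-yl]methanol | CC1(C)[C@H]2CCC(=C)[C@H](CO)O[C@@]2(C)CC[C@@H]1Br | intermediate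
22 | (2R,5aR,7S,9aS)-7-bromo-2-(bromomethyl)-6,6,9a-trimethyl-3-methylidenedecahydro-1-benzoxepine | CC1(C)[C@H]2CCC(=C)[C@H](CBr)O[C@@]2(C)CC[C@@H]1Br | intermediate
23 | (2R,5aR,7S,9aS)-7-bromo-2-(bromomethyl)-6,6,9a-trimethyloctahydro-2H-spiro[1-benzoxepine-3,2'-oxirane] (both C3 epimers) | CC1(C)[C@H]2CCC3(CO3)[C@H](CBr)O[C@@]2(C)CC[C@@H]1Br | intermediate
24 | trimethylsilyl ether of 25 (at C12) | CC1(C)[C@H]2CC=C(CO[Si](C)(C)C)[C@H](CBr)O[C@@]2(C)CC[C@@H]1Br | intermediate
25 | [(2R,5aR,7S,9aS)-7-bromo-2-(bromomethyl)-6,6,9a-trimethyl-2,5,5a,6,7,8,9,9a-octahydro-1-benzoxepin-3-yl]methanol | CC1(C)[C@H]2CC=C(CO)[C@H](CBr)O[C@@]2(C)CC[C@@H]1Br | target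

## Step count and least certain steps

Total: 18 steps. Longest linear sequence: 15 steps (steps 4 to 18, from 5); the bromoalkene branch (steps 1 to 3) joins at step 12.

**Step 15 (key step).** The likely failures are closure at C12 with allylic transposition (also seven-membered), or a slow medium-ring closure that lets acid-induced rearrangement or intermolecular opening of the vinyl epoxide take over. The fallback changes the electrophile and skips the epoxide. It sets out from triol 18, which is converted with trimethyl orthoacetate and PPTS into the cyclic orthoester F1. BF3·OEt2 at low temperature ionises F1 to the dioxolanylium ion, which the C7 hydroxyl should open at allylic C2 with inversion to give the C1 acetate F2. Methanolysis (K2CO3, MeOH) returns to the route at 21.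

**Step 8.** Backside attack on the equatorial, neopentyl C10–O bond is slow, so the oxyphosphonium intermediate may ionise, with ring contraction or methyl shift, or eliminate. The fallback separates activation from substitution. From 10, Tf2O and pyridine give the triflate F3, which is displaced by Bu4NBr in toluene, a non-ionising medium, to rejoin the route at 11.

**Step 12.** Transmetalation to the hindered, α-branched alkenylpalladium may be slow, which would favour protodezincation or β-hydride elimination of the alkyl partner. The fallback forms C3–C4 by acylation and installs the methylene afterwards. Zinc reagent 16 (from 15) undergoes Fukuyama coupling (PdCl2(PPh3)2, toluene) with S-ethyl (4R)-2,2-dimethyl-1,3-dioxolane-4-carbothioate F4, made from commercial methyl (R)-glycerate acetonide, to give the ketone F5. Non-basic methylenation with the Tebbe reagent Cp2Ti(μ-Cl)(μ-CH2)AlMe2 returns to the route at 17.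

**Step 18.** Proton loss may occur from C2 (enol ether), a hydride may shift from C2 to the C3 cation, or DBU may attack the primary bromide. The fallback puts an oxygen on C4 first, so that the alkene can only move to C3=C4. From 22, SeO2 (cat.) and t-BuOOH in CH2Cl2 should hydroxylate the ring methylene C4 in preference to the C2 methine, giving the allylic alcohol F6 (either C4 epimer). Ph3SiOReO3-catalysed 1,3-transposition in Et2O at 0 °C then leads to the primary alcohol with the trisubstituted ring alkene and rejoins the route at 25, replacing steps 17 and 18.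

## Further compounds

F1 | step 15 | cyclic methyl orthoacetate of the 1,2-diol of 18 | CC1(C)[C@@H](CCC(=C)[C@H]2COC(C)(OC)O2)[C@@](C)(O)CC[C@@H]1Br
F2 | step 15 | [(2R,5aR,7S,9aS)-7-bromo-6,6,9a-trimethyl-3-methylidenedecahydro-1-benzoxepin-2-yl]methyl acetate | CC1(C)[C@H]2CCC(=C)[C@H](COC(C)=O)O[C@@]2(C)CC[C@@H]1Br
F3 | step 8 | (3aR,5R,7aS)-4,4,7a-trimethyl-2-oxooctahydro-1-benzofuran-5-yl trifluoromethanesulfonate | CC1(C)[C@H]2CC(=O)O[C@@]2(C)CC[C@H]1OS(=O)(=O)C(F)(F)F
F4 | step 12 | S-ethyl (4R)-2,2-dimethyl-1,3-dioxolane-4-carbothioate | CCSC(=O)[C@H]1COC(C)(C)O1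
F5 | step 12 | 3-[(1R,2S,5S)-5-bromo-2,6,6-trimethyl-2-(triethylsilyloxy)cyclohexyl]-1-[(4R)-2,2-dimethyl-1,3-dioxolan-4-yl]propan-1-one | CC1(C)[C@@H](CCC(=O)[C@H]2COC(C)(C)O2)[C@@](C)(O[Si](CC)(CC)CC)CC[C@@H]1Br
F6 | step 18 | (2R,5aR,7S,9aS)-7-bromo-2-(bromomethyl)-6,6,9a-trimethyl-3-methylidenedecahydro-1-benzoxepin-4-ol (either C4 epimer) | CC1(C)[C@H]2CC(O)C(=C)[C@H](CBr)O[C@@]2(C)CC[C@@H]1Br
A1 | alternative 1 | (5S)-5-{2-[(2R)-3,3-dimethyloxiran-2-yl]ethyl}-5-methylfuran-2(5H)-one | C[C@@]1(CC[C@H]2OC2(C)C)OC(=O)C=C1
A2 | alternative 1 | (3aR,5R,7aS)-5-hydroxy-4,4,7a-trimethylhexahydro-1-benzofuran-2(3H)-one | CC1(C)[C@H]2CC(=O)O[C@@]2(C)CC[C@H]1O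
A3 | alternative 2 | (S)-4-bromo-1,3,3-trimethylcyclohex-1-ene | CC1=CC(C)(C)[C@@H](Br)CC1
A4 | alternative 2 | (3aR,5S,7aS)-5-bromo-4,4,7a-trimethylhexahydro-1-benzofuran-2(3H)-one | CC1(C)[C@H]2CC(=O)O[C@@]2(C)CC[C@@H]1Br
A5 | alternative 3 | (3aR,5S,7aS)-5-bromo-4,4,7a-trimethyl-3a,4,5,6,7,7a-hexahydro-1-benzofuran | CC1(C)[C@H]2C=CO[C@@]2(C)CC[C@@H]1Br
A6 | alternative 3 | methyl propiolate | C#CC(=O)OC
A7 | alternative 3 | methyl (5aR,7S,9aS)-7-bromo-6,6,9a-trimethyl-5a,6,7,8,9,9a-hexahydro-1-benzoxepine-3-carboxylate | CC1(C)[C@H]2C=CC(C(=O)OC)=CO[C@@]2(C)CC[C@@H]1Br
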